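## Retrosynthetic overview

1. Target ⇒ its C9 O‑TBS ether, so the last step only cleaves Si–O (polyketide numbering: C1 = pyrone C=O, C9 = carbinol carbon).
2. Both carbocycles are opened together along the polyketide fold. Cutting the arene bond C6–C15 (second aldol) and the cyclohexenone bond C7–C12 (first aldol) gives an open‑chain C9‑silyloxy tetraketone that ends in the 4‑hydroxy‑2‑pyrone.
3. Two Claisen cuts in the open chain (C11–C12 and C6–C7) give three pieces. These are 7‑methyloctane‑2,4‑dione (C12–C19), monomethyl (R)‑3‑TBSO‑glutarate (C7–C11, which brings the only stereocentre) and triacetic acid lactone (C1–C6).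
4. The diketone ⇒ methyl isoamyl ketone + ethyl acetate (Claisen).
5. Ring order forward: pyrone (present from triacetic acid lactone) → cyclohexenone ring (C7–C12) → benzene ring (C6–C15). The last C–C coupling and both carbocyclisations run in one flask.

Assumption: metal salts (enolates, dianions) of a numbered compound count as that compound and get no number of their own. TBS = tert‑butyldimethylsilyl. Compound 4 is bought as the single (R)‑enantiomer (bulk statin side‑chain acid).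

## Route

Step 1
Reactants: 1 5‑methylhexan‑2‑one (methyl isoamyl ketone); 2 ethyl acetate
Product: 3 7‑methyloctane‑2,4‑dione
Conditions: NaH (2 equiv), THF, reflux; aq. HCl
Reagents that add atoms: none
Why: Crossed Claisen condensation under equilibrating conditions acylates the methyl group of the ketone, because only that product forms the unhindered β‑diketonate that drives the equilibrium; no stereocentre is involved.

Step 2
Reactants: 4 (3R)‑3‑(TBSO)‑5‑methoxy‑5‑oxopentanoic acid; 5 4‑hydroxy‑6‑methyl‑2H‑pyran‑2‑one (triacetic acid lactone)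
Product: 7 methyl (3R)‑3‑(TBSO)‑6‑(4‑hydroxy‑2‑oxo‑2H‑pyran‑6‑yl)‑5‑oxohexanoate, via acyl imidazolide 6 (not isolated)
Conditions: 4, CDI, THF, rt; cannulate into 5 (3.2 equiv) + LDA (6.4 equiv), THF, −78 → −30 → −78 °C, 1 h; AcOH at −78 °C
Reagents that add atoms: 1,1'‑carbonyldiimidazole, O=C(n1ccnc1)n1ccnc1 (supplies only the imidazolyl group of intermediate 6; none of its atoms remain in 7)
Why: Claisen‑type C‑acylation of a Hauser–Harris dianion, in which the last‑formed, most basic carbanion (the C6‑methyl of 5) attacks the acyl imidazolide far faster than the methyl ester at −78 °C, the excess dianion absorbs the imidazole N–H and the acidic C6–H of the product, and the C9 stereocentre of 4 is only carried along.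

Step 3
Reactants: 7 methyl (3R)‑3‑(TBSO)‑6‑(4‑hydroxy‑2‑oxo‑2H‑pyran‑6‑yl)‑5‑oxohexanoate; 3 7‑methyloctane‑2,4‑dione
Product: 10 6‑{(7R)‑7‑(TBSO)‑4‑hydroxy‑2‑(3‑methylbutyl)‑5‑oxo‑5,6,7,8‑tetrahydronaphthalen‑1‑yl}‑4‑hydroxy‑2H‑pyran‑2‑one, via open‑chain tetraketone 8 (not isolated), via acylcyclohexenone 9 (not isolated)
Conditions: 3 (5 equiv), LDA (10 equiv), THF, −78 → 0 °C; 7, −78 → 0 °C, 2 h; AcOH to pH ≈ 7, Ca(OAc)2 (2 equiv), MeOH, 0 °C → rt, 16 h, same flask
Reagents that add atoms: none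
Why: Proposed new method: the terminal carbanion (C12) of the dianion of 3 acylates the methyl ester of 7 (dianion Claisen), excess dianion having first turned 7 into its pyronate/C6‑enolate, which blocks enolisation towards C8, and the polyanion of 8 stays inert until buffered; at pH ≈ 7 with Ca2+ the only doubly activated carbon that can reach a non‑chelated ketone through a six‑membered transition state is C12 → C7 (Knoevenagel‑type aldol, E1cB loss of water, giving 9), whereupon C6, now a vinylogous and pyrone‑activated CH2 held cis to the side chain across C7=C12, adds to C15 and loss of water with enolisation of C13 gives the phenol 10; the sp3 C9 centre is a spectator and stays (R), and the near‑neutral buffer is chosen because stronger base would expel TBSO− and aromatise the second ring; the closest known reaction types are the Harris aldol aromatisation of partially protected β‑polyketones and the Yamaguchi Ca(OAc)2‑induced cyclisation of glutarate‑derived polyoxo chains, and what is new is keeping the β‑silyloxy ketone and closing both rings in the acylation flask.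

Step 4
Reactants: 10 6‑{(7R)‑7‑(TBSO)‑4‑hydroxy‑2‑(3‑methylbutyl)‑5‑oxo‑5,6,7,8‑tetrahydronaphthalen‑1‑yl}‑4‑hydroxy‑2H‑pyran‑2‑one
Product: 11 6‑[(7R)‑4,7‑dihydroxy‑2‑(3‑methylbutyl)‑5‑oxo‑5,6,7,8‑tetrahydronaphthalen‑1‑yl]‑4‑hydroxy‑2H‑pyran‑2‑one (target)
Conditions: HF·pyridine, THF/pyridine, 0 °C → rt
Reagents that add atoms: none
Why: Fluoride‑driven desilylation in a weakly acidic, non‑basic medium cleaves only Si–O, so no enolate forms for E1cB dehydration to the naphthol and the C–O bond at the stereocentre is untouched ((R) retained).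

## Compound list

1 | 5‑methylhexan‑2‑one | CC(C)CCC(C)=O | starting material
2 | ethyl acetate | CCOC(C)=O | starting material
3 | 7‑methyloctane‑2,4‑dione | CC(C)CCC(=O)CC(C)=O | intermediate
4 | (3R)‑3‑[(tert‑butyldimethylsilyl)oxy]‑5‑methoxy‑5‑oxopentanoic acid | COC(=O)C[C@H](O[Si](C)(C)C(C)(C)C)CC(=O)O | starting material
5 | 4‑hydroxy‑6‑methyl‑2H‑pyran‑2‑one (triacetic acid lactone) | Cc1cc(O)cc(=O)o1 | starting material
6 | methyl (3R)‑3‑[(tert‑butyldimethylsilyl)oxy]‑5‑(1H‑imidazol‑1‑yl)‑5‑oxopentanoate | COC(=O)C[C@H](O[Si](C)(C)C(C)(C)C)CC(=O)n1ccnc1 | intermediate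
7 | methyl (3R)‑3‑[(tert‑butyldimethylsilyl)oxy]‑6‑(4‑hydroxy‑2‑oxo‑2H‑pyran‑6‑yl)‑5‑oxohexanoate | COC(=O)C[C@H](O[Si](C)(C)C(C)(C)C)CC(=O)Cc1cc(O)cc(=O)o1 | intermediate
8 | 6‑{(4R)‑4‑[(tert‑butyldimethylsilyl)oxy]‑13‑methyl‑2,6,8,10‑tetraoxotetradecyl}‑4‑hydroxy‑2H‑pyran‑2‑one | CC(C)CCC(=O)CC(=O)CC(=O)C[C@H](O[Si](C)(C)C(C)(C)C)CC(=O)Cc1cc(O)cc(=O)o1 | intermediate
9 | 6‑{[(5R)‑5‑[(tert‑butyldimethylsilyl)oxy]‑2‑(6‑methyl‑3‑oxoheptanoyl)‑3‑oxocyclohex‑1‑en‑1‑yl]methyl}‑4‑hydroxy‑2H‑pyran‑2‑one | CC(C)CCC(=O)CC(=O)C1=C(Cc2cc(O)cc(=O)o2)C[C@@H](O[Si](C)(C)C(C)(C)C)CC1=O | intermediate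
10 | 6‑{(7R)‑7‑[(tert‑butyldimethylsilyl)oxy]‑4‑hydroxy‑2‑(3‑methylbutyl)‑5‑oxo‑5,6,7,8‑tetrahydronaphthalen‑1‑yl}‑4‑hydroxy‑2H‑pyran‑2‑one | CC(C)CCc1cc(O)c2c(c1-c1cc(O)cc(=O)o1)C[C@@H](O[Si](C)(C)C(C)(C)C)CC2=O | intermediate
11 | 6‑[(7R)‑4,7‑dihydroxy‑2‑(3‑methylbutyl)‑5‑oxo‑5,6,7,8‑tetrahydronaphthalen‑1‑yl]‑4‑hydroxy‑2H‑pyran‑2‑one, i.e. (3R)‑3,8‑dihydroxy‑5‑(4‑hydroxy‑2‑oxo‑2H‑pyran‑6‑yl)‑6‑(3‑methylbutyl)‑3,4‑dihydronaphthalen‑1(2H)‑one | CC(C)CCc1cc(O)c2c(c1-c1cc(O)cc(=O)o1)C[C@@H](O)CC2=O | target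

## Step count and risks

Total step count: 4. Longest linear sequence: 3 steps (4 → 7 → 10 → 11, or equally 1 → 3 → 10 → 11).

**Risk 1, step 3.** There are three failure modes.
- The dianionic ester 7 may be too deactivated to be acylated.
- The open chain 8 may close differently (C6 → C11, C10 → C15, or a γ‑pyrone).
- TBSO− may be lost, with aromatisation to the naphthalenediol.

The fallback is a Fujimoto–Belleau‑type annulation in place of a Claisen reaction on an open‑chain ester. It sets out from 7.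
- The ester is saponified (LiOH, THF/H2O, 0 °C) to (3R)‑3‑(TBSO)‑6‑(4‑hydroxy‑2‑oxo‑2H‑pyran‑6‑yl)‑5‑oxohexanoic acid F1.
- F1 is cyclodehydrated under dilution with EDC·HCl in CH2Cl2, without DMAP so that no O→C acyl shift occurs. This gives the enol lactone (4R,6Z)‑4‑(TBSO)‑6‑[(4‑hydroxy‑2‑oxo‑2H‑pyran‑6‑yl)methylidene]oxan‑2‑one F2.
- In F2, C11 is an activated enol ester and C6 no longer carries an acidic CH2, so the substrate bears one negative charge fewer.
- The dianion of 3 opens F2 at C11 already at −78 °C, with the C7 enolate itself as the leaving group.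
- This delivers the lithium salt of 8 cold and without free methoxide, where the route is rejoined. Buffering as in step 3 then takes 8 through 9 to 10.

**Risk 2, step 2.** The hard dianion of 5 may act as a base on 6, giving a ketene or E1cB loss of TBSO−. The C6 anion of 7 may also close onto the ester in a Dieckmann reaction, giving an achiral dione.

The fallback is a soft, decarboxylative malonate‑type Claisen (Masamune–Brooks). It sets out from 5.
- The dianion of 5 is quenched with CO2 to give (4‑hydroxy‑2‑oxo‑2H‑pyran‑6‑yl)acetic acid F3.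
- The magnesium salt of F3 (i‑PrMgCl, THF) is combined at rt with imidazolide 6.
- This gives (5R)‑5‑(TBSO)‑2‑(4‑hydroxy‑2‑oxo‑2H‑pyran‑6‑yl)‑7‑methoxy‑3,7‑dioxoheptanoic acid F4 as a mixture of C2 epimers.
- F4 decarboxylates on mildly acidic work‑up and comes back to the route at 7.

**Risk 3, step 4.** The β‑hydroxy tetralone may dehydrate to the fully aromatic naphthol during or after desilylation.

The fallback runs the cascade without a protecting group. It sets out from 7.
- The silyl group is removed at this stage (HF·pyridine, THF, 0 °C), where no aromatisation can drive loss of water. This gives methyl (3R)‑3‑hydroxy‑6‑(4‑hydroxy‑2‑oxo‑2H‑pyran‑6‑yl)‑5‑oxohexanoate F5.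
- F5 is treated with one further equivalent of the dianion of 3. The C9 alkoxide shields the ester from E1cB, as in Claisen condensations of unprotected β‑hydroxy esters.
- This gives 6‑[(4R)‑4‑hydroxy‑13‑methyl‑2,6,8,10‑tetraoxotetradecyl]‑4‑hydroxy‑2H‑pyran‑2‑one F6.
- In the same Ca(OAc)2 buffer, F6 closes through 6‑{[(5R)‑5‑hydroxy‑2‑(6‑methyl‑3‑oxoheptanoyl)‑3‑oxocyclohex‑1‑en‑1‑yl]methyl}‑4‑hydroxy‑2H‑pyran‑2‑one F7 and comes back to the route directly at 11.

## Further compounds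

F1 | step 3 | (3R)‑3‑[(tert‑butyldimethylsilyl)oxy]‑6‑(4‑hydroxy‑2‑oxo‑2H‑pyran‑6‑yl)‑5‑oxohexanoic acid | OC(=O)C[C@H](O[Si](C)(C)C(C)(C)C)CC(=O)Cc1cc(O)cc(=O)o1
F2 | step 3 | (4R,6Z)‑4‑[(tert‑butyldimethylsilyl)oxy]‑6‑[(4‑hydroxy‑2‑oxo‑2H‑pyran‑6‑yl)methylidene]oxan‑2‑one | O=C1C[C@H](O[Si](C)(C)C(C)(C)C)C/C(=C/c2cc(O)cc(=O)o2)O1
F3 | step 2 | (4‑hydroxy‑2‑oxo‑2H‑pyran‑6‑yl)acetic acid | OC(=O)Cc1cc(O)cc(=O)o1
F4 | step 2 | (5R)‑5‑[(tert‑butyldimethylsilyl)oxy]‑2‑(4‑hydroxy‑2‑oxo‑2H‑pyran‑6‑yl)‑7‑methoxy‑3,7‑dioxoheptanoic acid (C2 epimers) | COC(=O)C[C@H](O[Si](C)(C)C(C)(C)C)CC(=O)C(C(=O)O)c1cc(O)cc(=O)o1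
F5 | step 4 | methyl (3R)‑3‑hydroxy‑6‑(4‑hydroxy‑2‑oxo‑2H‑pyran‑6‑yl)‑5‑oxohexanoate | COC(=O)C[C@H](O)CC(=O)Cc1cc(O)cc(=O)o1
F6 | step 4 | 6‑[(4R)‑4‑hydroxy‑13‑methyl‑2,6,8,10‑tetraoxotetradecyl]‑4‑hydroxy‑2H‑pyran‑2‑one | CC(C)CCC(=O)CC(=O)CC(=O)C[C@H](O)CC(=O)Cc1cc(O)cc(=O)o1
F7 | step 4 | 6‑{[(5R)‑5‑hydroxy‑2‑(6‑methyl‑3‑oxoheptanoyl)‑3‑oxocyclohex‑1‑en‑1‑yl]methyl}‑4‑hydroxy‑2H‑pyran‑2‑one | CC(C)CCC(=O)CC(=O)C1=C(Cc2cc(O)cc(=O)o2)C[C@@H](O)CC1=O
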